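**Assumption:** the target has no stereocentre and no stereogenic double bond (C3=C3a is locked in the ring), so "single enantiomer" means the achiral compound itself; intermediates 3, 6 and 7 are racemic and their stereocentres are erased later.

**Retrosynthetic overview**
1. Peniophorin 10 comes from its bis(methyl ether) 9 by BBr3 demethylation (last step).
2. 9 is the enol (quinone methide) tautomer of o-quinone 8, made by IBX ortho-oxygenation of 6-hydroxybenzofuranone 7 at C5, its only free ortho carbon.
3. The lactone ring of 7 comes from the symmetric resorcinol 4 and 4-methoxymandelic acid 5 by Friedel–Crafts alkylation and lactonisation. The symmetry of 4 removes the phenyl-versus-hydroxyphenyl regiochemistry problem of a terphenylquinone condensation.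
4. 4 comes from commercial 5-aryl-cyclohexane-1,3-dione 1 by Pd α-arylation with bromobenzene 2, then dehydrogenation.
5. Ring order: six-membered carbocycle (bought, then aromatised), then the lactone ring, then oxidation to the quinonoid level.

**Route**

Step 1
Reactants: 1 5-(4-methoxyphenyl)cyclohexane-1,3-dione; 2 bromobenzene
Product: 3 rac-3-hydroxy-5-(4-methoxyphenyl)-2-phenylcyclohex-2-en-1-one (enol form of the 2-phenyl-1,3-dione)
Conditions: Pd(OAc)2 (2 mol %), t-BuXPhos (4 mol %), K3PO4, 1,4-dioxane, 100 °C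
Reagents that add atoms: none
Why: Pd-catalysed α-arylation of the 1,3-dione enolate (Buchwald-type enolate arylation) puts the phenyl on C2, the only carbon between both carbonyls, and stops at mono-arylation because the product rests as a hindered stabilised enolate.

Step 2
Reactants: 3 rac-3-hydroxy-5-(4-methoxyphenyl)-2-phenylcyclohex-2-en-1-one
Product: 4 5-(4-methoxyphenyl)-2-phenylbenzene-1,3-diol
Conditions: 10 % Pd/C (10 mol %), triglyme, 200 °C, Ar sweep
Reagents that add atoms: none
Why: Catalytic dehydrogenation (aromatisation) over Pd/C removes one H2 and the dienone tautomerises irreversibly to the resorcinol, which leaves the anisyl ether intact and gives a symmetric ring whose two free positions are equivalent.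

Step 3
Reactants: 4 5-(4-methoxyphenyl)-2-phenylbenzene-1,3-diol; 5 (RS)-4-methoxymandelic acid
Product: 7 rac-6-hydroxy-3,4-bis(4-methoxyphenyl)-7-phenyl-1-benzofuran-2(3H)-one, via Friedel-Crafts hydroxy acid 6 (not isolated)
Conditions: 5 (1.05 equiv, slow addition), TsOH·H2O (20 mol %), ClCH2CH2Cl, reflux, Dean–Stark
Reagents that add atoms: none
Why: Acid-catalysed Friedel–Crafts alkylation by the 4-methoxybenzylic cation at the resorcinol carbon ortho to one OH and para to the other (the two free positions are identical by symmetry), followed by lactonisation of the adjacent OH, builds the 3-arylbenzofuranone, whose new C3 centre is racemic and disappears in step 4.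

Step 4
Reactants: 7 rac-6-hydroxy-3,4-bis(4-methoxyphenyl)-7-phenyl-1-benzofuran-2(3H)-one
Product: 9 5-hydroxy-3,4-bis(4-methoxyphenyl)-7-phenyl-1-benzofuran-2,6-dione (peniophorin di-O-methyl ether), via o-quinone tautomer 8 (not isolated)
Conditions: IBX (1.2 equiv), DMF, rt, dark
Reagents that add atoms: IBX (2-iodoxybenzoic acid), O=C1OI(=O)(O)c2ccccc12
Why: IBX-mediated regioselective ortho-oxygenation of the phenol delivers oxygen to C5, the only free position ortho to the C6 hydroxyl, and the resulting o-quinone tautomerises through its doubly activated C3–H to the hydrogen-bonded hydroxy quinone methide, making C3 sp2.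

Step 5
Reactants: 9 5-hydroxy-3,4-bis(4-methoxyphenyl)-7-phenyl-1-benzofuran-2,6-dione
Product: 10 peniophorin, 5-hydroxy-3,4-bis(4-hydroxyphenyl)-7-phenyl-1-benzofuran-2,6-dione
Conditions: BBr3 (6 equiv), CH2Cl2, −78 °C → rt; then H2O
Reagents that add atoms: none
Why: Lewis-acid aryl methyl ether cleavage (bromide SN2 at the methyl groups of the boron-complexed ethers) frees both phenols, while the enol lactone and hydroxy quinone methide only complex boron and are restored on aqueous quench.

**Compound list**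
1 | 5-(4-methoxyphenyl)cyclohexane-1,3-dione | COc1ccc(cc1)C1CC(=O)CC(=O)C1 | starting material
2 | bromobenzene | Brc1ccccc1 | starting material
3 | rac-3-hydroxy-5-(4-methoxyphenyl)-2-phenylcyclohex-2-en-1-one | COc1ccc(cc1)C1CC(=O)C(c2ccccc2)=C(O)C1 | intermediate
4 | 5-(4-methoxyphenyl)-2-phenylbenzene-1,3-diol | COc1ccc(cc1)-c1cc(O)c(-c2ccccc2)c(O)c1 | intermediate
5 | (RS)-4-methoxymandelic acid | COc1ccc(cc1)C(O)C(O)=O | starting material
6 | rac-2-[2,4-dihydroxy-6-(4-methoxyphenyl)-3-phenylphenyl]-2-(4-methoxyphenyl)acetic acid | COc1ccc(cc1)C(C(O)=O)c1c(O)c(-c2ccccc2)c(O)cc1-c1ccc(OC)cc1 | intermediate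
7 | rac-6-hydroxy-3,4-bis(4-methoxyphenyl)-7-phenyl-1-benzofuran-2(3H)-one | COc1ccc(cc1)C1C(=O)Oc2c(-c3ccccc3)c(O)cc(-c3ccc(OC)cc3)c12 | intermediate
8 | rac-3,4-bis(4-methoxyphenyl)-7-phenyl-3H-1-benzofuran-2,5,6-trione | COc1ccc(cc1)C1C(=O)OC2=C(c3ccccc3)C(=O)C(=O)C(c3ccc(OC)cc3)=C12 | intermediate
9 | 5-hydroxy-3,4-bis(4-methoxyphenyl)-7-phenyl-1-benzofuran-2,6-dione | O=C1OC2=C(c3ccccc3)C(=O)C(O)=C(c3ccc(OC)cc3)C2=C1c1ccc(OC)cc1 | intermediate
10 | peniophorin | O=C1OC2=C(c3ccccc3)C(=O)C(O)=C(c3ccc(O)cc3)C2=C1c1ccc(O)cc1 | target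

**Total step count:** 5
**Longest linear sequence:** 5 steps (1 → 3 → 4 → 7 → 9 → 10)

**Three steps most likely to fail**

Step 2 (aromatisation). At 200 °C over Pd/C the dione can disproportionate by hydrogen transfer or lose oxygen to give 3-arylphenols. The fallback sets out from 3 and comes back at 4, and stages the oxidation through an electron-rich diene instead of a thermal surface dehydrogenation. Exhaustive O-silylation of 3 (TMSOTf, Et3N, CH2Cl2, 0 °C) gives rac-1,3-bis(trimethylsilyloxy)-5-(4-methoxyphenyl)-2-phenylcyclohexa-1,3-diene F1. DDQ in benzene at rt abstracts hydride from its allylic, benzylic C5–H and aromatises it to 5-(4-methoxyphenyl)-2-phenyl-1,3-bis(trimethylsilyloxy)benzene F2. Dilute HCl in THF then removes the silyl groups to give 4.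

Step 3 (Friedel–Crafts annulation). The carbon to be alkylated is flanked by an OH and a biaryl ring, and the free cation may instead attack the anisyl ring, oligomerise 5, or annulate twice. The fallback sets out from 4 and comes back at 7, and replaces the free cation with a titanium-phenoxide-templated ortho-hydroxyalkylation. Treating 4 with TiCl4 and commercial ethyl (4-methoxyphenyl)glyoxylate in CH2Cl2 (−20 °C → rt) delivers the ketone to the ortho carbon within the Ti chelate, giving rac-ethyl 2-[2,4-dihydroxy-6-(4-methoxyphenyl)-3-phenylphenyl]-2-hydroxy-2-(4-methoxyphenyl)acetate F3. This lactonises in the flask to rac-3,6-dihydroxy-3,4-bis(4-methoxyphenyl)-7-phenyl-1-benzofuran-2(3H)-one F4. Ionic hydrogenation (Et3SiH, TFA, CH2Cl2) of the tertiary benzylic alcohol, through the para-quinone methide cation, then gives 7.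

Step 4 (IBX ortho-oxygenation). The acidic C3–H of 7 may divert the oxidation to plain dehydrogenation, giving the 5-unsubstituted para-quinone methide instead of oxygen transfer. The fallback sets out from 4 and comes back at 9, and introduces the extra oxygen before the lactone ring is built.
- Fremy's salt (KH2PO4 buffer, acetone/water) oxidises the symmetric resorcinol para to one OH, giving 2-hydroxy-6-(4-methoxyphenyl)-3-phenyl-1,4-benzoquinone F5.
- Na2S2O4 reduces it to 6-(4-methoxyphenyl)-3-phenylbenzene-1,2,4-triol F6.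
- The single free ring position of F6 is alkylated by 5 (TsOH, ClCH2CH2Cl, reflux) to rac-2-[2,4,5-trihydroxy-6-(4-methoxyphenyl)-3-phenylphenyl]-2-(4-methoxyphenyl)acetic acid F7.
- F7 lactonises in the flask onto its only ortho OH to give rac-5,6-dihydroxy-3,4-bis(4-methoxyphenyl)-7-phenyl-1-benzofuran-2(3H)-one F8.
- Ag2O (or air) oxidises this catechol to o-quinone 8, which tautomerises to 9.

**Further compounds**
F1 | step 2 | rac-1,3-bis(trimethylsilyloxy)-5-(4-methoxyphenyl)-2-phenylcyclohexa-1,3-diene | COc1ccc(cc1)C1CC(O[Si](C)(C)C)=C(c2ccccc2)C(O[Si](C)(C)C)=C1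
F2 | step 2 | 5-(4-methoxyphenyl)-2-phenyl-1,3-bis(trimethylsilyloxy)benzene | COc1ccc(cc1)-c1cc(O[Si](C)(C)C)c(-c2ccccc2)c(O[Si](C)(C)C)c1
F3 | step 3 | rac-ethyl 2-[2,4-dihydroxy-6-(4-methoxyphenyl)-3-phenylphenyl]-2-hydroxy-2-(4-methoxyphenyl)acetate | CCOC(=O)C(O)(c1ccc(OC)cc1)c1c(O)c(-c2ccccc2)c(O)cc1-c1ccc(OC)cc1
F4 | step 3 | rac-3,6-dihydroxy-3,4-bis(4-methoxyphenyl)-7-phenyl-1-benzofuran-2(3H)-one | COc1ccc(cc1)C1(O)C(=O)Oc2c(-c3ccccc3)c(O)cc(-c3ccc(OC)cc3)c12
F5 | step 4 | 2-hydroxy-6-(4-methoxyphenyl)-3-phenyl-1,4-benzoquinone | COc1ccc(cc1)C1=CC(=O)C(c2ccccc2)=C(O)C1=O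
F6 | step 4 | 6-(4-methoxyphenyl)-3-phenylbenzene-1,2,4-triol | COc1ccc(cc1)-c1cc(O)c(-c2ccccc2)c(O)c1O
F7 | step 4 | rac-2-[2,4,5-trihydroxy-6-(4-methoxyphenyl)-3-phenylphenyl]-2-(4-methoxyphenyl)acetic acid | COc1ccc(cc1)C(C(O)=O)c1c(O)c(-c2ccccc2)c(O)c(O)c1-c1ccc(OC)cc1
F8 | step 4 | rac-5,6-dihydroxy-3,4-bis(4-methoxyphenyl)-7-phenyl-1-benzofuran-2(3H)-one | COc1ccc(cc1)C1C(=O)Oc2c(-c3ccccc3)c(O)c(O)c(-c3ccc(OC)cc3)c12
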